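## Structural features

The target is a cyclolignan of the 1-aryl-1,2-dihydronaphthalene type: ring A is a benzene ring with methoxyl groups at C6, C7 and C8, fused through C4a and C8a to ring B (C1 to C4), which holds a trisubstituted styrene-type double bond C3=C4. C1 carries a 3,4-dimethoxyphenyl group, and C2 and C3 each carry a hydroxymethyl group. The two stereocentres, C1 (R) and C2 (S), are neighbours and trans to each other; C1 is a doubly benzylic methine pressed against the C8 methoxyl, and C2 is an allylic methine. The fragile points are the 1,2-dihydronaphthalene itself (two hydrogens away from a naphthalene, and able to shift its double bond under base or acid), the doubly benzylic C1–H, and the allylic alcohol at C3. The real difficulty is the absolute configuration at C1 and C2, which must be set while ring B is built between two very similar electron-rich arenes. The skeleton is a dimer of two C6–C3 units: ring A with C4, C3 and its CH2OH is a sinapyl unit, and the pendant ring with C1, C2 and its CH2OH is a feruloyl unit, joined at C2–C3 and at C1–C8a. The key step uses exactly this: the para oxygen of each ring allows a phenoxyl radical with spin at C2 or C3, C8a is ortho and para to methoxyl groups and so nucleophilic, and the two CH2OH carbons can be carried as ester carbonyls bridged by a chiral diol.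

## Logic of the disconnections

10 from 9. The two CH2OH carbons of 10 are raised to the ester level; in the forward sense hydride cuts the two acyl–oxygen bonds that tie the C2 and C3 carboxyl carbons to the diol unit of 9. One operation then makes both alcohols and detaches the chiral tether, which comes back as 2. The demand is a 1,2-selective reduction of a conjugated ester that leaves C3=C4 in place and does not enolise C2.

9 from 8. The two aryl O–CH3 bonds, at O7 and at O4 of the pendant ring, are cut. The phenols must be free for the ring-forming oxidation and capped afterwards, and doing this after the key step costs one step. The demand is an alkylation mild enough for the base-sensitive C2–H and the dihydronaphthalene.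

8 from 5. C2–C3 and C1–C8a are cut, which opens both the ten-membered dilactone and ring B and leaves two cinnamate arms on one diol. Here the tricyclic skeleton and both stereocentres are exchanged for two flat C6–C3 units. The forward step must pair the two different arms with each other and not with a second molecule, close ring B with the syringyl carbon, and choose one face at C2 under the influence of the dioxolane stereocentres.

5 from 3 and 4. The O–CH2 bond of the sinapate ester is cut (the alkyl–oxygen bond, since the forward step is a Mitsunobu displacement). This removes one whole arm and leaves a monoester. The demand is esterification of an unprotected hydroxycinnamic acid in the presence of three phenols.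

3 from 1 and 2. The remaining O–CH2 ester bond is cut, leaving three commercial compounds. Because 2 is C2-symmetric, either hydroxyl gives the same monoester. The demand is to stop at the monoester, which an excess of 2 secures.

## Other disconnections considered

Alternative 1: Ring B is cut at C1–C2 and C3–C4. Ring A with both benzylic carbons then forms aldehyde A1, and C2, C3 and both future CH2OH carbons form dimethyl fumarate A2.
- **Forward step:** irradiation of A1 would let the excited carbonyl take a hydrogen from the diarylmethane CH2. The hydroxy-o-quinodimethane so formed would add A2 on a Ti(Oi-Pr)4/TADDOL-type complex to give tetralin A3. Loss of water across C3–C4 would give diester A4, and ester reduction the target.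
- **In favour:** ring A arrives with all three methoxyl groups, so there is no doubt which ring becomes ring A and no phenol has to be oxidised or methylated; on this point the alternative is better than the chosen plan. The trans geometry of A2 passes to C2/C3. The absolute configuration would come from a catalyst and not from a stoichiometric tether, an advantage in principle.
- **Against:** the metal-templated photoenol cycloaddition is worked out for ortho-methyl benzaldehydes and two-point-binding enone partners. A1 puts an aryl group on the diene terminus (its orientation decides C1) and A2 binds weakly, so the level of enantiocontrol would have to be found. Two of the four stereocentres of A3 are destroyed again on the way to A4, and that dehydration must spare the epimerisable C2–H.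
- **Comparison:** A1 needs two to three steps, so the two plans would be about equal in length, and equal in the base sensitivity at C2. The alternative is the better on regiochemical certainty and convergence. The chosen plan is the better in needing no asymmetric photochemistry outside its usual scope and in drawing its chirality from an inexpensive, recoverable diol.

Alternative 2: Ring A itself is taken apart. C4a–C8a and C5–C6 are cut and the C6 oxygen is traced to a furan oxygen, which leads to furyl enyne A5 with C1 and C2 already in place.
- **Forward step:** on heating, the 3,4-dimethoxyfuran of A5 would add across the terminal alkyne and close ring B, and the oxygen bridge would open with aromatisation to phenol A6. Methylation of O6 and removal of the two silyl groups would finish the synthesis.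
- **Correction of a descriptor:** the enyne double bond must hold the alkyne cis to C2. Because CH2OSi outranks C2 in the sequence rules, this geometry is (E), although a cis-enyne is meant.
- **In favour:** both stereocentres are set before the ring-forming step by acyclic methods and pass through it untouched, so the absolute configuration does not depend on relay through a medium ring; this is better than in the chosen plan. The oxygenation pattern of ring A is unambiguous, and the key step needs neither metal nor oxidant.
- **Against:** A5 is harder to make than the two C6–C3 halves of the target. It needs an acid-sensitive electron-rich furan, a C1 methine flanked by two aromatic rings that can epimerise, and a trisubstituted enyne of defined geometry, and would take well over ten steps. An unactivated terminal alkyne is a reluctant partner for a furan, so high temperature and reversibility are to be expected. Two more steps follow A6.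
- **Comparison:** on structure, the alternative spends its effort building an aromatic ring that sinapic acid supplies ready-made. On mechanism, its pericyclic step is the cleaner and more predictable event, a real advantage over a radical cascade with several selectivity questions. On step economy the chosen plan is far ahead.

Alternative 3: C2–C3 and C4–C4a are cut, together with the lactone, giving diarylallyl propiolate A7.
- **Forward step:** the C4a=C8a bond of the trimethoxyphenyl ring and C1=C2 would act as diene toward the propiolate triple bond, closing ring B and the lactone at once. A hydrogen shift from C4a to C1 would restore ring A and give lactone A8, and one hydride reduction of A8 would give the target. The alkene of A7 must be (E), with the trimethoxyphenyl ring trans to the CH2O arm, for that ring to become ring A.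
- **In favour:** all five methoxyl groups are present from the start and no protecting group or oxidant is needed. The position of the lactone carbonyl is irrelevant because both carbons end as CH2OH. With about three steps to A7 the count would equal or undercut the chosen plan; for the racemate this would be the better route.
- **Against:** A7 is achiral and nothing in a thermal cycloaddition chooses between the enantiomers of A8, so a resolution or an auxiliary would have to be added. The geometrical purity of a 1,1-diarylalkene with two similar aryl groups is hard to secure and to keep at the temperatures a dearomatising cycloaddition needs. Further dehydrogenation to the arylnaphthalene lactone is the usual sink.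
- **Comparison:** both plans make C2–C3 in the ring-forming step. The hydrogen shift is a stepwise proton transfer, so trans C1/C2 rests on thermodynamic preference; this is no worse than the chosen plan, where C1 is also set under the influence of C2. The alternative avoids radicals and has fewer questions about which ring closes (equal or better). The chosen plan has the decisive feature for a single enantiomer: a source of absolute configuration built into the substrate.

Key step: step 3

The enantiomer of the tether that delivers the (1R,2S) series drawn for 8 is chosen by trial. The facial sense of a coupling across a ten-membered ring cannot be assigned with confidence beforehand; the two enantiomers of 2 are equally available.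

Changes from the outline plan, with reasons:
- The phenols are left free from the start and the esters are made by Mitsunobu reaction, which removes both acetylations and the deacetylation (2 steps to the precursor in place of about 5).
- The oxidation is run in acetone containing only the water of the iron hydrate, so that the HCl released cannot hydrolyse the isopropylidene ketal.
- i-Bu2AlH replaces LiAlH4 in the last step, to avoid conjugate reduction of the cinnamate-type C3 ester.

## Route

Step 1
Reactants: 1 ferulic acid; 2 trans-2,2-dimethyl-1,3-dioxolane-4,5-dimethanol (a single enantiomer, whichever gives (1R,2S)-8 in step 3)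
Product: 3 [trans-5-(hydroxymethyl)-2,2-dimethyl-1,3-dioxolan-4-yl]methyl (E)-3-(4-hydroxy-3-methoxyphenyl)prop-2-enoate
Conditions: 2 (3 equiv), PPh3 (1.0 equiv), DIAD (1.0 equiv), THF, 0 °C → rt
Reagents that add atoms: none
Why: Mitsunobu esterification; the betaine from PPh3 and DIAD deprotonates only the carboxylic acid, which is far more acidic than the phenol, and the carboxylate displaces the alkoxyphosphonium at a primary CH2, so no stereocentre is touched and the phenol stays free. 2 is C2-symmetric, so either hydroxyl gives the same monoester, and its excess holds back the diester.

Step 2
Reactants: 3 monoferulate of 2; 4 sinapic acid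
Product: 5 mixed diester of 2 carrying (E)-3-(4-hydroxy-3-methoxyphenyl)prop-2-enoate on one CH2O arm and (E)-3-(4-hydroxy-3,5-dimethoxyphenyl)prop-2-enoate on the other
Conditions: 4 (1.2 equiv), PPh3, DIAD, THF, 0 °C → rt
Reagents that add atoms: none
Why: Second Mitsunobu esterification at the remaining primary hydroxyl; the carboxyl group of 4 again outcompetes the phenols as pronucleophile, and the neutral conditions leave both E-cinnamate double bonds and the ketal alone.

Step 3
Reactants: 5 mixed ferulate sinapate diester of 2
Product: 8 (1R,2S)-7-hydroxy-1-(4-hydroxy-3-methoxyphenyl)-6,8-dimethoxy-1,2-dihydronaphthalene-2,3-dicarboxylic acid cyclic diester of 2 (ten-membered dilactone), via bis(quinone methide) dilactone 6 (not isolated), via feruloyl quinone methide 7 (not isolated)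
Conditions: FeCl3·6H2O (2.2 equiv, added over 1 h), acetone, 5 at 2 mM, 0 °C → rt, Ar
Reagents that add atoms: none
Why: Trivalent iron removes one electron from each phenol, and the two phenoxyl radicals, whose spin extends to the carbons next to the ester carbonyls, combine within the molecule to form C2–C3 and give bis(quinone methide) 6. This closes the ten-membered dilactone by radical–radical recombination of two cinnamoyl arms held head to head by the six-atom tether, the same ring that templated head-to-head photodimerisation of tethered cinnamates produces. The sinapyl quinone methide of 6 then loses its C3 proton to give 7, which restores that ring as an electron-rich phenol and sets up the (E)-configured C3=C4 bond. Ring B closes when C8a adds to C1 of the remaining quinone methide, a 6-exo-trig Friedel–Crafts-type 1,6-addition helped by the HCl that the oxidation releases. The closest known reaction type is the FeCl3 dimerisation of sinapate esters to 1-aryl-1,2-dihydronaphthalene-2,3-dicarboxylates. C2 is set in the coupling event by the dioxolane, whose trans substituents twist the tether so that one face of the feruloyl β-carbon is turned toward the sinapyl β-carbon; C1 is set in the ring closure by C2, the aryl group ending anti to the C2 carboxyl, which is also the more stable arrangement next to the C8 methoxyl. The step needs β–β pairing inside the molecule (secured by the tether, the high dilution and the blocked C5 of the syringyl ring) and closure by the syringyl ring (its attacking carbon is ortho and para to methoxyl groups, and the guaiacyl quinone methide is the more electrophilic of the two). Acetone with only the water of the hydrate keeps the isopropylidene ketal (exchange with the solvent is degenerate) and denies the quinone methides a water nucleophile.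

Step 4
Reactants: 8 tethered bis-phenol dilactone
Product: 9 (1R,2S)-1-(3,4-dimethoxyphenyl)-6,7,8-trimethoxy-1,2-dihydronaphthalene-2,3-dicarboxylic acid cyclic diester of 2
Conditions: MeI, K2CO3, acetone, 45 °C, Ar, dark
Reagents that add atoms: iodomethane, CI
Why: Williamson ether synthesis on the two phenolates; carbonate in acetone deprotonates the phenols but not C2–H, so C3=C4 and the trans C1/C2 relation should be kept, and argon keeps the phenolate from aerobic dehydrogenation to the naphthalene.

Step 5
Reactants: 9 tethered pentamethoxy dilactone
Product: 10 [(1R,2S)-1-(3,4-dimethoxyphenyl)-3-(hydroxymethyl)-6,7,8-trimethoxy-1,2-dihydronaphthalen-2-yl]methanol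
Conditions: i-Bu2AlH (8 equiv), CH2Cl2, −78 → 0 °C; aq. potassium sodium tartrate
Reagents that add atoms: none
Why: Hydride reduction of both esters to primary alcohols; i-Bu2AlH reduces the conjugated C3 ester in 1,2-fashion and leaves C3=C4, and cleavage of both acyl–oxygen bonds releases the tether as 2. C1 and C2 are not touched, because no basic or enolising conditions arise.

## Compound list

1 | ferulic acid, (E)-3-(4-hydroxy-3-methoxyphenyl)prop-2-enoic acid | COc1cc(/C=C/C(=O)O)ccc1O | starting material
2 | trans-2,2-dimethyl-1,3-dioxolane-4,5-dimethanol (2,3-O-isopropylidenethreitol, a single enantiomer; dioxolane stereocentres left unspecified in the SMILES of 2 and of all its esters) | OCC1OC(C)(C)OC1CO | starting material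
3 | [trans-5-(hydroxymethyl)-2,2-dimethyl-1,3-dioxolan-4-yl]methyl (E)-3-(4-hydroxy-3-methoxyphenyl)prop-2-enoate | COc1cc(/C=C/C(=O)OCC2OC(C)(C)OC2CO)ccc1O | intermediate
4 | sinapic acid, (E)-3-(4-hydroxy-3,5-dimethoxyphenyl)prop-2-enoic acid | COc1cc(/C=C/C(=O)O)cc(OC)c1O | starting material
5 | mixed ferulate sinapate diester of 2 | COc1cc(/C=C/C(=O)OCC2OC(C)(C)OC2COC(=O)/C=C/c3cc(OC)c(O)c(OC)c3)ccc1O | intermediate
6 | bis(quinone methide) ten-membered dilactone from β–β coupling (configuration at the sinapyl β-carbon not defined, not isolated) | O=C1C=CC(=C[C@@H]2C(=O)OCC3OC(C)(C)OC3COC(=O)C2C=C4C=C(OC)C(=O)C(OC)=C4)C=C1OC | intermediate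
7 | feruloyl quinone methide with rearomatised (E)-sinapylidene unit on the ten-membered dilactone (not isolated) | O=C1C=CC(=C[C@@H]2C(=O)OCC3OC(C)(C)OC3COC(=O)/C2=C/c4cc(OC)c(O)c(OC)c4)C=C1OC | intermediate
8 | (1R,2S)-7-hydroxy-1-(4-hydroxy-3-methoxyphenyl)-6,8-dimethoxy-1,2-dihydronaphthalene-2,3-dicarboxylic acid cyclic diester of 2 | Oc1ccc([C@@H]2c3c(cc(OC)c(O)c3OC)C=C4C(=O)OCC5OC(C)(C)OC5COC(=O)[C@@H]24)cc1OC | intermediate
9 | (1R,2S)-1-(3,4-dimethoxyphenyl)-6,7,8-trimethoxy-1,2-dihydronaphthalene-2,3-dicarboxylic acid cyclic diester of 2 | COc1ccc([C@@H]2c3c(cc(OC)c(OC)c3OC)C=C4C(=O)OCC5OC(C)(C)OC5COC(=O)[C@@H]24)cc1OC | intermediate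
10 | [(1R,2S)-1-(3,4-dimethoxyphenyl)-3-(hydroxymethyl)-6,7,8-trimethoxy-1,2-dihydronaphthalen-2-yl]methanol | COc1ccc([C@@H]2c3c(cc(OC)c(OC)c3OC)C=C(CO)[C@H]2CO)cc1OC | target

## Step count and least certain steps

Total step count: 5. Longest linear sequence: 5 steps (1 → 3 → 5 → 8 → 9 → 10).

Step 3 (key step).
- **What may go wrong:** the radicals may pair in other ways, through guaiacyl C5 or between two molecules to give oligomers, or ring B may be closed by the guaiacyl ring onto the sinapyl quinone methide. Both follow from the unblocked C5 of the feruloyl ring and from the strain of a ten-membered ring. Weak face selection by a tether three atoms away from the reacting carbons would come on top, as would loss of the ketal if HCl acts for long.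
- **Fallback (sets out from 2 and 4, returns at 9):** a feruloyl unit blocked by bromine. 5-Bromoferulic acid F1 (from 5-bromovanillin and malonic acid by Knoevenagel–Doebner condensation) would be joined to 2 as in step 1 to give monoester F2, and then to 4 as in step 2 to give mixed diester F3. Bromine at guaiacyl C5 shuts off coupling at that carbon and hinders and deactivates the neighbouring C6, so that β–β coupling and closure by the syringyl ring remain. Oxidation as in step 3 would give bromo dilactone F4, and methylation as in step 4 its bis(methyl ether) F5. Hydrodebromination with zerovalent palladium (Pd(PPh3)4, HCO2Na, DMF, 80 °C) would return to 9.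

Step 1.
- **What may go wrong:** double esterification of the diol, or alkylation of the phenol oxygen by the activated alcohol once the carboxylic acid is used up; both hydroxyls of 2 are equivalent and a phenol is itself a Mitsunobu pronucleophile.
- **Fallback (sets out from 1, returns at 3):** mask the phenol and acylate in place of alkylating. Acetylation of 1 (Ac2O, pyridine) would give 4-O-acetylferulic acid F6. Carbodiimide coupling with excess 2 (EDC·HCl, DMAP, CH2Cl2) would give acetylated monoester F7, and aminolysis of the aryl acetate with pyrrolidine would give 3.

Step 2.
- **What may go wrong:** sluggish esterification and competing O-alkylation of the phenols, because sinapic acid dissolves poorly and its carboxylate, conjugated to a para-hydroxyl, is a weak nucleophile.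
- **Fallback (sets out from 3, returns at 5):** build the sinapate on the tether. Heating 3 with Meldrum's acid (toluene, 90 °C) would give malonate half-ester F8. Knoevenagel–Doebner condensation of F8 with syringaldehyde (pyridine, cat. piperidine, 60 °C) would give 5 with loss of CO2 and the E geometry.

Step 4.
- **What may go wrong:** base-induced migration of C3=C4 into conjugation with both esters through deprotonation at C2, epimerisation at C2, or oxidative aromatisation of the phenolate; C2–H is α to an ester and allylic, and the C1 aryl group is a para-hydroxyphenyl.
- **Fallback (sets out from 8, returns at 10):** reverse the order of the last two steps. Reduction of 8 with excess i-Bu2AlH would give phenolic diol F9, in which C2 no longer carries an acidifying carbonyl. Methylation of the two phenols only (MeI, K2CO3, acetone; the alcohols are not deprotonated) would give 10.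

## Further compounds

F1 | step 3 | (E)-3-(3-bromo-4-hydroxy-5-methoxyphenyl)prop-2-enoic acid (5-bromoferulic acid) | COc1cc(/C=C/C(=O)O)cc(Br)c1O
F2 | step 3 | [trans-5-(hydroxymethyl)-2,2-dimethyl-1,3-dioxolan-4-yl]methyl (E)-3-(3-bromo-4-hydroxy-5-methoxyphenyl)prop-2-enoate | COc1cc(/C=C/C(=O)OCC2OC(C)(C)OC2CO)cc(Br)c1O
F3 | step 3 | mixed 5-bromoferulate sinapate diester of 2 | COc1cc(/C=C/C(=O)OCC2OC(C)(C)OC2COC(=O)/C=C/c3cc(OC)c(O)c(OC)c3)cc(Br)c1O
F4 | step 3 | (1R,2S)-1-(3-bromo-4-hydroxy-5-methoxyphenyl)-7-hydroxy-6,8-dimethoxy-1,2-dihydronaphthalene-2,3-dicarboxylic acid cyclic diester of 2 | Oc1c(Br)cc([C@@H]2c3c(cc(OC)c(O)c3OC)C=C4C(=O)OCC5OC(C)(C)OC5COC(=O)[C@@H]24)cc1OC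
F5 | step 3 | (1R,2S)-1-(3-bromo-4,5-dimethoxyphenyl)-6,7,8-trimethoxy-1,2-dihydronaphthalene-2,3-dicarboxylic acid cyclic diester of 2 | COc1c(Br)cc([C@@H]2c3c(cc(OC)c(OC)c3OC)C=C4C(=O)OCC5OC(C)(C)OC5COC(=O)[C@@H]24)cc1OC
F6 | step 1 | (E)-3-(4-acetoxy-3-methoxyphenyl)prop-2-enoic acid (4-O-acetylferulic acid) | COc1cc(/C=C/C(=O)O)ccc1OC(C)=O
F7 | step 1 | [trans-5-(hydroxymethyl)-2,2-dimethyl-1,3-dioxolan-4-yl]methyl (E)-3-(4-acetoxy-3-methoxyphenyl)prop-2-enoate | COc1cc(/C=C/C(=O)OCC2OC(C)(C)OC2CO)ccc1OC(C)=O
F8 | step 2 | malonic acid mono ester of 3 (malonate half-ester on the free CH2OH of 3) | COc1cc(/C=C/C(=O)OCC2OC(C)(C)OC2COC(=O)CC(=O)O)ccc1O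
F9 | step 4 | [(1R,2S)-7-hydroxy-1-(4-hydroxy-3-methoxyphenyl)-3-(hydroxymethyl)-6,8-dimethoxy-1,2-dihydronaphthalen-2-yl]methanol | Oc1ccc([C@@H]2c3c(cc(OC)c(O)c3OC)C=C(CO)[C@H]2CO)cc1OC
A1 | alternative 1 | 2-(3,4-dimethoxybenzyl)-3,4,5-trimethoxybenzaldehyde | COc1ccc(Cc2c(C=O)cc(OC)c(OC)c2OC)cc1OC
A2 | alternative 1 | dimethyl fumarate | COC(=O)/C=C/C(=O)OC
A3 | alternative 1 | dimethyl 1-(3,4-dimethoxyphenyl)-4-hydroxy-6,7,8-trimethoxy-1,2,3,4-tetrahydronaphthalene-2,3-dicarboxylate (C1 aryl, C3 ester and C4 hydroxyl cis; C2 ester trans; C1 and C2 as in 10) | COc1ccc([C@@H]2c3c(cc(OC)c(OC)c3OC)[C@H](O)[C@H](C(=O)OC)[C@H]2C(=O)OC)cc1OC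
A4 | alternative 1 | dimethyl (1R,2S)-1-(3,4-dimethoxyphenyl)-6,7,8-trimethoxy-1,2-dihydronaphthalene-2,3-dicarboxylate | COc1ccc([C@@H]2c3c(cc(OC)c(OC)c3OC)C=C(C(=O)OC)[C@H]2C(=O)OC)cc1OC
A5 | alternative 2 | furyl enyne: 1-(3,4-dimethoxyphenyl)-1-(3,4-dimethoxyfuran-2-yl)-2,3-bis(tert-butyldimethylsilyloxymethyl)hex-3-en-5-yne, alkyne cis to C2, C1 and C2 as in 10 | COc1ccc([C@H](c2occ(OC)c2OC)[C@H](CO[Si](C)(C)C(C)(C)C)/C(CO[Si](C)(C)C(C)(C)C)=C\C#C)cc1OC
A6 | alternative 2 | (1R,2S)-configured 6-hydroxy-7,8-dimethoxy-1-(3,4-dimethoxyphenyl)-2,3-bis(tert-butyldimethylsilyloxymethyl)-1,2-dihydronaphthalene | COc1ccc([C@@H]2c3c(cc(O)c(OC)c3OC)C=C(CO[Si](C)(C)C(C)(C)C)[C@H]2CO[Si](C)(C)C(C)(C)C)cc1OC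
A7 | alternative 3 | (E)-3-(3,4-dimethoxyphenyl)-3-(3,4,5-trimethoxyphenyl)prop-2-en-1-yl prop-2-ynoate | C#CC(=O)OC/C=C(\c1ccc(OC)c(OC)c1)c1cc(OC)c(OC)c(OC)c1
A8 | alternative 3 | trans-1-(3,4-dimethoxyphenyl)-6,7,8-trimethoxy-1,2-dihydronaphthalene 2,3-fused butyrolactone, carbonyl on C3, C1 and C2 as in 10 | COc1ccc([C@@H]2c3c(cc(OC)c(OC)c3OC)C=C3C(=O)OC[C@@H]23)cc1OC
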